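# Proposed total synthesis of CNP0198957.4, [(3S,4S,5R,6R)-5-(benzoyloxy)-3,4,6-trihydroxycyclohex-1-en-1-yl]methyl benzoate

Atom labels C1–C7 and O3–O7 are those of the target throughout: C1 carries C7H2OBz, C2 is the vinylic CH, C3–C6 are the carbinol carbons, and the benzoate sits on O5.

## Structural features

The target has a single carbocycle, a cyclohexene (ring A), with no ring fusion; the two phenyl rings are only the aryl parts of two benzoate esters. The four sp3 carbons C3–C6 follow one another around the ring and each bears an oxygen: free hydroxyls on C3, C4 and C6, and a benzoate on C5. These four stereocentres are contiguous and all four oxygens lie on the same face of the ring, (3S,4S,5R,6R). The fragile points are the O5 benzoate, which sits between two cis hydroxyls and can migrate to O4 or O6 under base, and the allylic C–O bonds at C3, C6 and C7; the ring as a whole is only two eliminations away from an aromatic compound. The carbon skeleton (six ring carbons plus C7) is trivial, and the real difficulty is the all-cis tetraol, whose second diol must be placed on the more crowded face, together with the absolute configuration and the placing of benzoates on O5 and O7 only, among five oxygens. The key step exploits the C5–C6 cis-diol that lies next to the substituted alkene carbon C1 of ring A: this is the 2,3-cis-dihydrodiol pattern that toluene dioxygenase writes into a monosubstituted benzene. The C1=C2–C3=C4 diene is then the residue of the arene, and a bromine on C1 stands in for C7.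

## Logic of the disconnections

**13 back to 11 (through 12).** The bonds cut in the forward sense are the O6–CH2Ar ether bond and the two ketal C–O bonds on O3 and O4. A benzoate flanked by cis hydroxyls should meet its free neighbours only once, at the very end and under acid. The gain is that 11 has no free hydroxyl, so acyl migration is impossible before the last step. The demand is that both masks leave under one acidic regime that spares the esters and the allylic C–O bonds.

**11 back to 9 and 10.** The two ester C(=O)–O bonds at O5 and O7 are cut together, because both acyl groups are the same and 10 can install both. Two acylation steps become one and 9 is a simple diol. The demand is that 9 has exactly these two hydroxyls free and that two equivalents of 10 are taken up.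

**9 back to 7 and 8.** The sp2–sp3 bond C1–C7 is cut, because C7 is a one-carbon unit on an alkene carbon that can carry a halide. This separates the six-carbon ring of 7, which is of arene origin, from 8, which supplies the single carbon. The demand is that the vinyl bromide survives every earlier step and that the coupling tolerates the free O5–H, so that the benzoates can wait until after it.

**7 back to 6.** The ketal C–O bonds on O3 and O4 are cut; the ketal serves only to single out O5. The demand is regioselection between two cis-diol pairs, O3/O4 against O4/O5.

**6 back to 4 (through 5).** The bonds C3–O3 and C4–O4 are cut, since a cis-diol maps onto an alkene. This returns the C1=C2–C3=C4 diene. The demand is twofold: oxidation of C3=C4 and not C1=C2, and delivery of both oxygens to the face that already carries O5 and O6. That face is the sterically disfavoured one, so the free O5–H of 4 must direct an amine-ligated osmium oxidant.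

**4 back to 3.** The benzylic C–H bond of the O6 ether is exchanged for a bond from that carbon to O5, which closes the cyclic acetal of 3. A direct monoprotection of the diol would go to O5, the less hindered hydroxyl, which is the wrong one. Opening the cyclic acetal with a Lewis-acidic aluminium hydride leaves the ether on the more hindered oxygen instead. The demand is that aluminium coordinates at O5 and not at O6.

**3 back to 2.** The two acetal C–O bonds are cut. The gain is the free diol; the demand is mild acid and low temperature, because 2 dehydrates easily.

**2 back to 1.** The bonds C5–O5 and C6–O6 are cut and the ring is rearomatised. The cis-diol beside the halogen-bearing carbon is exactly what the dioxygenase produces. The gain is that 1 is flat, cheap and has no stereocentre. The demand, which only the enzyme can meet, is oxidation of the bond next to the substituent from one enantioface without over-oxidation.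

## Other disconnections considered

**Alternative 1:** The ring would be cut at C1–C2 and C5–C6. This divides it into furan A1 (C2 to C5 and the oxygen that becomes O5) and 3-acryloyloxazolidin-2-one A2 (C1, C6 and C7). In the forward direction the chiral divalent copper Lewis acid [Cu(t-Bu-box)](SbF6)2 would chelate A2 and lead to the endo oxabicycle A3.

- In its favour: the carbocycle and C7 come from two cheap achiral partners in one catalytic asymmetric step. C7 is present from the start, so no organotin is needed; on this point it is better than the chosen plan. Base-induced opening of the oxygen bridge would reveal O5–H and the C1=C2 bond together. The same hydroxyl-directed osmylation of C3=C4 would then be needed, so the two plans are equal on the all-cis question at C3–C5.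
- Against it here: furan cycloadditions are reversible, so A3 must be made and kept cold. The bridge oxygen supplies only O5. C6 arrives as a CH2 group and would need a late allylic C–H oxidation with cis selectivity, for which there is no directing handle. After bridge opening the ring is one dehydration away from aromaticity. C7 comes at the carboxyl oxidation level and needs a reduction timed before the benzoates.
- Comparison: absolute control by a chiral catalyst is comparable in principle to control by the enzyme. The oxygen at C6 that the dioxygenase supplies at the outset is missing, however, and several more steps would be expected.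

**Alternative 2:** The ring would be cut at C3–C4 and C5–C6. (1E,3E)-1,4-Diacetoxybuta-1,3-diene A4 supplies C6, C1, C2 and C3 with O6 and O3; vinylene carbonate A5 supplies C4 and C5 with their oxygens. A thermal endo Diels–Alder reaction would give the meso all-cis adduct A6.

- In its favour: all four carbinol stereocentres and their all-cis relation are set in one concerted step by the diene geometry, the cis dienophile and the endo rule. This is better than the chosen plan, which needs two separate oxidations and a delivery against the steric bias. No metal and no enzyme are needed.
- Against it here: A6 is meso, so the absolute configuration depends on a later desymmetrising benzoylation. That step must choose O5 over its enantiotopic partner O4 and over O3 and O6. The C1=C2 bond is unsubstituted, so C7 needs a separate C–C bond formation, for example oxidation at C6, a Morita–Baylis–Hillman hydroxymethylation at C1 and a 1,2-reduction. This would run on a substrate prone to elimination and acyl migration. The cycloaddition needs forcing temperature.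
- Comparison: the chosen plan obtains absolute configuration and the C1 handle at the outset, where this plan obtains relative configuration at the outset. The protecting-group burden is about equal, and the step count would be expected to be higher.

**Alternative 3:** The ring would be cut at C2–C3. The precursor is the 5-enopyranoside A7, in which sugar C2, C3 and C4 are the future C4, C5 and C6. With Hg(OCOCF3)2 in aqueous acetone, oxymercuration of the enol ether expels the anomeric methoxy group, and the α-mercurio ketone adds to the unmasked aldehyde in a Ferrier carbocyclization to give the cyclohexanone A8.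

- In its favour: three of the four stereocentres and the absolute configuration come from the sugar pool. The benzoate sits on O5 from the start with no regiochemical doubt, which is better than the chosen plan with its two regioselective operations at oxygen. The ring closure is a well-understood ionic process.
- Against it here: the all-cis D-allo series is not a commodity and needs an inversion at C3 of a common hexose, followed by a long protecting-group sequence to A7. A toxic divalent mercury salt is used. C3 is set in the aldol step and its cis relation to O4 is not assured. A8 is a β-hydroxy ketone, and any enolisation towards C2, needed to introduce C7 and the C1=C2 bond, invites β-elimination of O3. Silyl and benzoyl groups can migrate under the basic conditions required.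
- Comparison: the carbocycle has to be made, whereas the chosen plan starts with it. The chosen plan is shorter by a wide margin, and neither plan is free of a heavy-metal reagent.

Key step: step 1

## Remarks before the steps

- Assumption: the acetal carbon of 3 should form as a mixture of both epimers; it is left unspecified because step 3 turns it into a CH2 group.
- Stoichiometry of step 7: two molecules of 10 are taken up, one for O5 and one for O7. The first is the numbered reactant and the second is entered as the atom-adding reagent of that step.
- Safety choices: OsO4 is used once, as a pre-made CH2Cl2 solution in a closed system, and is destroyed with Na2SO3 in the same flask. The organotin is confined to one step and removed with aqueous KF. Mercury, azides, peroxides and strongly basic organometallics are avoided.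
- Dienes 3 and 4 are kept cold and used promptly, because such dienes dimerise by [4+2] cycloaddition on standing.

## Steps

Step 1
Reactants: 1 bromobenzene
Product: 2 (1S,2S)-3-bromocyclohexa-3,5-diene-1,2-diol
Conditions: E. coli JM109(pDTG601) whole cells, IPTG induction, glucose-fed aerated fermenter (O2 from air), pH 7.0, 30–35 °C, 1 metered in; broth extracted with base-washed EtOAc, crystallisation
Reagents that add atoms: dioxygen, O=O
Why: Toluene dioxygenase is a three-component Rieske non-heme iron system in which a reductase and a ferredoxin pass two electrons from NADH to the oxygenase; there O2 is bound at the mononuclear iron centre and both of its atoms are transferred to the same face of one arene C=C bond, so the future C5–O5 and C6–O6 bonds form cis in one event. This is the standard enzymatic cis-dihydroxylation of a monosubstituted benzene by recombinant whole cells, and bromobenzene is a routine substrate for it. No ring is closed; the step removes aromaticity and leaves the C1=C2–C3=C4 diene. Both new stereocentres are fixed by the active site, which holds the halogen in the pocket that takes the methyl group of toluene and therefore oxidises the 2,3-bond from a single enantioface to give the (1S,2S) diol, the configuration needed at C5 and C6. The step needs regioselectivity for the bond next to the substituent and freedom from over-oxidation; the first is a property of the enzyme, and the second is secured because the host carries the dioxygenase genes without the diol dehydrogenase, so 2 should accumulate. Substrate toxicity is held in check by metered feeding, and the cells regenerate NADH from glucose. The bromine stays on the future C1, where it later deactivates C1=C2 and serves as the coupling handle for C7.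

Step 2
Reactants: 2 (1S,2S)-3-bromocyclohexa-3,5-diene-1,2-diol
Product: 3 (3aS,7aS)-4-bromo-2-(4-methoxyphenyl)-3a,7a-dihydro-1,3-benzodioxole
Conditions: 4-MeOC6H4CH(OMe)2 (1.2 equiv), CSA (cat.), CH2Cl2, −20 °C; Et3N quench; used at once
Reagents that add atoms: 4-methoxybenzaldehyde dimethyl acetal, COc1ccc(C(OC)OC)cc1
Why: Acid-catalysed transacetalisation of a cis-1,2-diol is fast at low temperature, which should keep the acid-sensitive dienediol from dehydrating to a bromophenol. No ring stereocentre is touched and the configuration of the acetal carbon is irrelevant.

Step 3
Reactants: 3 (3aS,7aS)-4-bromo-2-(4-methoxyphenyl)-3a,7a-dihydro-1,3-benzodioxole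
Product: 4 (1S,6S)-5-bromo-6-[(4-methoxyphenyl)methoxy]cyclohexa-2,4-dien-1-ol
Conditions: i-Bu2AlH (3 equiv), CH2Cl2, −78 → 0 °C; aq. KNaC4H4O6 (potassium sodium tartrate) work-up
Reagents that add atoms: none
Why: Regioselective reductive opening of an arylidene acetal by a Lewis-acidic hydride: aluminium should bind the more accessible and more basic O5 (O6 is crowded and made less basic by the neighbouring C–Br carbon), the O5–C(acetal) bond ionises to an aryl-stabilised oxocarbenium ion, and hydride delivery leaves the ether on O6 and frees O5–H. The ring C–O bonds are not broken, so C5 and C6 keep their configuration.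

Step 4
Reactants: 4 (1S,6S)-5-bromo-6-[(4-methoxyphenyl)methoxy]cyclohexa-2,4-dien-1-ol
Product: 6 (1S,2S,3S,6S)-5-bromo-6-[(4-methoxyphenyl)methoxy]cyclohex-4-ene-1,2,3-triol, via TMEDA-chelated cyclic osmate ester 5 (not isolated)
Conditions: OsO4 (1.05 equiv), TMEDA (1.1 equiv), CH2Cl2, −78 °C; then aq. Na2SO3, THF, 60 °C
Reagents that add atoms: osmium tetroxide, O=[Os](=O)(=O)=O
Why: Hydrogen-bond-directed dihydroxylation of a cyclic allylic alcohol: the diamine makes the oxo ligands of OsO4 good hydrogen-bond acceptors, so O5–H should hold the reagent and steer the [3+2] addition to the face of C3=C4 that carries O5, which sets C3 and C4 cis to C5 and C6 against the steric bias. C1=C2 should be spared because bromine lowers its electron density and no free allylic O–H serves it. The hexavalent osmium ester 5 is then hydrolysed by aqueous Na2SO3.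

Step 5
Reactants: 6 (1S,2S,3S,6S)-5-bromo-6-[(4-methoxyphenyl)methoxy]cyclohex-4-ene-1,2,3-triol
Product: 7 (3aR,4S,5S,7aS)-6-bromo-5-[(4-methoxyphenyl)methoxy]-2,2-dimethyl-3a,4,5,7a-tetrahydro-1,3-benzodioxol-4-ol
Conditions: Me2C(OMe)2 (3 equiv), PPTS (cat.), acetone, 0 °C → rt; Et3N quench
Reagents that add atoms: 2,2-dimethoxypropane, COC(C)(C)OC
Why: Acid-catalysed ketalisation of a cis-1,2-diol under equilibrating conditions. The O3/O4 ketal should be preferred over the O4/O5 isomer because O3 is the least hindered hydroxyl (allylic, beside the vinylic CH), whereas a dioxolane on O4/O5 would be pressed against the cis O6 ether; O5–H remains as the only free hydroxyl.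

Step 6
Reactants: 7 (3aR,4S,5S,7aS)-6-bromo-5-[(4-methoxyphenyl)methoxy]-2,2-dimethyl-3a,4,5,7a-tetrahydro-1,3-benzodioxol-4-ol; 8 (tributylstannyl)methanol
Product: 9 (3aR,4R,5R,7aS)-6-(hydroxymethyl)-5-[(4-methoxyphenyl)methoxy]-2,2-dimethyl-3a,4,5,7a-tetrahydro-1,3-benzodioxol-4-ol
Conditions: Pd(PPh3)4 (10 mol%), 8 (1.5 equiv), 1,4-dioxane, 100 °C, degassed; aq. KF work-up
Reagents that add atoms: none
Why: Stille coupling of an alkenyl bromide with an α-hydroxymethylstannane: zerovalent palladium inserts into C1–Br, the oxygen-activated CH2OH group is transferred in preference to butyl, and reductive elimination forms C1–C7 with the alkene in place. The free hydroxyl, the ketal and the benzylic ether are inert and no stereocentre is involved.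

Step 7
Reactants: 9 (3aR,4R,5R,7aS)-6-(hydroxymethyl)-5-[(4-methoxyphenyl)methoxy]-2,2-dimethyl-3a,4,5,7a-tetrahydro-1,3-benzodioxol-4-ol; 10 benzoyl chloride
Product: 11 [(3aS,6R,7R,7aS)-7-(benzoyloxy)-6-[(4-methoxyphenyl)methoxy]-2,2-dimethyl-3a,6,7,7a-tetrahydro-1,3-benzodioxol-5-yl]methyl benzoate
Conditions: 10 (2.6 equiv in all), pyridine, DMAP (cat.), CH2Cl2, 0 °C → rt
Reagents that add atoms: benzoyl chloride (the second equivalent of 10), O=C(Cl)c1ccccc1
Why: DMAP-catalysed acylation of the only two free hydroxyls, primary allylic O7 and secondary O5, should install both benzoates of the target in one operation, each hydroxyl taking up one molecule of 10. Only O–H bonds react, so C5 keeps its configuration.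

Step 8
Reactants: 11 [(3aS,6R,7R,7aS)-7-(benzoyloxy)-6-[(4-methoxyphenyl)methoxy]-2,2-dimethyl-3a,6,7,7a-tetrahydro-1,3-benzodioxol-5-yl]methyl benzoate
Product: 13 [(3S,4S,5R,6R)-5-(benzoyloxy)-3,4,6-trihydroxycyclohex-1-en-1-yl]methyl benzoate, via 6-hydroxy acetonide dibenzoate 12 (not isolated)
Conditions: TFA–CH2Cl2 (1:9), anisole (5 equiv), 0 °C; then H2O, 0 °C → rt; toluene co-evaporation, no basic wash
Reagents that add atoms: none
Why: Acidolysis of the 4-methoxybenzyl ether (loss of the stabilised benzyl cation, trapped by anisole) followed by acid hydrolysis of the isopropylidene ketal; both cleave C–O bonds outside the ring, so all four stereocentres are retained. Base-free acidic conditions are chosen because benzoate migration from O5 to the cis O4 or O6 is base-promoted and slow in acid.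

## Compound list

1 | bromobenzene | Brc1ccccc1 | starting material
2 | (1S,2S)-3-bromocyclohexa-3,5-diene-1,2-diol | BrC1=CC=C[C@H](O)[C@@H]1O | intermediate
3 | (3aS,7aS)-4-bromo-2-(4-methoxyphenyl)-3a,7a-dihydro-1,3-benzodioxole, acetal carbon as a mixture of epimers | BrC1=CC=C[C@@H]2OC(c3ccc(OC)cc3)O[C@H]12 | intermediate
4 | (1S,6S)-5-bromo-6-[(4-methoxyphenyl)methoxy]cyclohexa-2,4-dien-1-ol | BrC1=CC=C[C@H](O)[C@@H]1OCc2ccc(OC)cc2 | intermediate
5 | cyclic dioxo-osmate ester (hexavalent osmium) spanning O3 and O4 of 6, chelated by TMEDA, O5–H free; SMILES written with the diamine as a separate component | BrC1=C[C@@H]3O[Os](=O)(=O)O[C@@H]3[C@H](O)[C@@H]1OCc2ccc(OC)cc2.CN(C)CCN(C)C | intermediate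
6 | (1S,2S,3S,6S)-5-bromo-6-[(4-methoxyphenyl)methoxy]cyclohex-4-ene-1,2,3-triol, all four oxygens cis | BrC1=C[C@H](O)[C@H](O)[C@H](O)[C@@H]1OCc2ccc(OC)cc2 | intermediate
7 | (3aR,4S,5S,7aS)-6-bromo-5-[(4-methoxyphenyl)methoxy]-2,2-dimethyl-3a,4,5,7a-tetrahydro-1,3-benzodioxol-4-ol | BrC1=C[C@@H]3OC(C)(C)O[C@@H]3[C@H](O)[C@@H]1OCc2ccc(OC)cc2 | intermediate
8 | (tributylstannyl)methanol | OC[Sn](CCCC)(CCCC)CCCC | starting material
9 | (3aR,4R,5R,7aS)-6-(hydroxymethyl)-5-[(4-methoxyphenyl)methoxy]-2,2-dimethyl-3a,4,5,7a-tetrahydro-1,3-benzodioxol-4-ol | OCC1=C[C@@H]3OC(C)(C)O[C@@H]3[C@H](O)[C@@H]1OCc2ccc(OC)cc2 | intermediate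
10 | benzoyl chloride | O=C(Cl)c1ccccc1 | starting material
11 | [(3aS,6R,7R,7aS)-7-(benzoyloxy)-6-[(4-methoxyphenyl)methoxy]-2,2-dimethyl-3a,6,7,7a-tetrahydro-1,3-benzodioxol-5-yl]methyl benzoate | O=C(OCC1=C[C@@H]3OC(C)(C)O[C@@H]3[C@H](OC(=O)c4ccccc4)[C@@H]1OCc2ccc(OC)cc2)c5ccccc5 | intermediate
12 | [(3aS,6R,7R,7aS)-7-(benzoyloxy)-6-hydroxy-2,2-dimethyl-3a,6,7,7a-tetrahydro-1,3-benzodioxol-5-yl]methyl benzoate | O=C(OCC1=C[C@@H]3OC(C)(C)O[C@@H]3[C@H](OC(=O)c4ccccc4)[C@@H]1O)c5ccccc5 | intermediate
13 | [(3S,4S,5R,6R)-5-(benzoyloxy)-3,4,6-trihydroxycyclohex-1-en-1-yl]methyl benzoate (CNP0198957.4) | O=C(OCC1=C[C@H](O)[C@H](O)[C@H](OC(=O)c2ccccc2)[C@@H]1O)c1ccccc1 | target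

## Step count and risk

Total step count: 8. Longest linear sequence: 8 steps (1 to 13); 8 and 10 are bought and enter at steps 6 and 7.

**Step 1 (key step).** The most likely failures are low conversion, because bromobenzene poisons the cells or the plasmid-borne activity is lost, and dehydration of 2 to bromophenols if the broth or extract turns acidic during isolation. Fallback: change the biocatalyst and not merely the fermentation settings. The blocked mutant Pseudomonas putida 39/D carries the same dioxygenase on the chromosome, lacks the diol dehydrogenase, and is induced with toluene vapour and not with IPTG. This fallback sets out from 1 and returns at 2 without any new compound.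

**Step 4.** The most likely failure is poor facial selectivity. O5–H may be held in an internal hydrogen bond to the neighbouring O6 ether and then fail to bind the osmium reagent, so that attack from the open face competes. Fallback: a Woodward cis-hydroxylation, which reaches the crowded face by a different logic. From 4, I2 and AgOAc in acetic acid should place the iodonium ion on the open face; acetate opens it at allylic C3 from the crowded face, and the acetoxy group then displaces iodide at C4. Wet acetic acid should hydrolyse the resulting dioxolanylium ion to the all-cis diol monoacetate F1 (drawn as the O3-acetate; the position of the acetyl group does not matter). K2CO3 in methanol removes the acetyl group and the route is rejoined at 6.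

**Step 3.** The most likely failures are opening of the acetal in the wrong sense, which would put the ether on O5, and loss of 3 through [4+2] dimerisation before it is reduced. Fallback: use the steric preference of the diol directly. From 2, thexyldimethylsilyl chloride and imidazole in DMF at −20 °C should silylate the less hindered O5 to give the O5 thexyldimethylsilyl ether F2. 4-Methoxybenzyl trichloroacetimidate with a catalytic amount of Sc(OTf)3 then etherifies O6 to give the silyl 4-methoxybenzyl diether F3. Bu4NF removes the silyl group and the route is rejoined at 4.

**Step 5.** The most likely failure is ketalisation across O4/O5 in place of O3/O4, which would later put the benzoate on O3. Fallback: benzoylate O5 while osmium still ties up O3 and O4, relying on the robustness of diamine-chelated osmate esters towards acylation. Ester 5 is isolated from step 4 and treated with 10, pyridine and DMAP to give the osmate ester O5-benzoate F4. Concentrated HCl in methanol at room temperature cleaves the osmium to give the 3,4-diol 5-benzoate F5. Me2C(OMe)2 and PPTS then give the bromo acetonide O5-benzoate F6, for which only one cis-diol is available. Coupling with 8 under Pd(PPh3)4 gives the C7 alcohol O5-benzoate F7, and benzoylation of O7 with 10 rejoins the route at 11.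

**Step 8.** The most likely failures are migration of the O5 benzoate to O4 or O6 once the flanking hydroxyls are free, and re-alkylation by the 4-methoxybenzyl cation. Fallback: remove the ether oxidatively and not by acid. From 11, DDQ in CH2Cl2 with pH 7 buffer gives 12, which is now isolated. Its ketal is then hydrolysed with aqueous acetic acid at 40 °C to reach 13, without any new compound.

**Step 6.** The most likely failures are slow transfer of the hydroxymethyl group from tin, with butyl transfer or protodebromination taking over at the hindered alkenyl bromide. Fallback: build C7 by carbonylation. From 7, Pd(OAc)2 with 1,3-bis(diphenylphosphino)propane, CO (1 atm), methanol and Et3N in DMF at 70 °C should give the methyl ester F8. i-Bu2AlH at −78 °C reduces it to the allylic alcohol and the route is rejoined at 9.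

## Further compounds

F0 | step 1 | none | none
F1 | step 4 | (1S,4S,5S,6R)-3-bromo-5,6-dihydroxy-4-[(4-methoxyphenyl)methoxy]cyclohex-2-en-1-yl acetate (O3-acetate of 6) | BrC1=C[C@H](OC(C)=O)[C@H](O)[C@H](O)[C@@H]1OCc2ccc(OC)cc2
F2 | step 3 | (1S,6S)-2-bromo-6-{[dimethyl(2,3-dimethylbutan-2-yl)silyl]oxy}cyclohexa-2,4-dien-1-ol | BrC1=CC=C[C@H](O[Si](C)(C)C(C)(C)C(C)C)[C@@H]1O
F3 | step 3 | {[(1S,6S)-5-bromo-6-[(4-methoxyphenyl)methoxy]cyclohexa-2,4-dien-1-yl]oxy}(dimethyl)(2,3-dimethylbutan-2-yl)silane | BrC1=CC=C[C@H](O[Si](C)(C)C(C)(C)C(C)C)[C@@H]1OCc2ccc(OC)cc2
F4 | step 5 | osmate ester 5 carrying a benzoyl group on O5 (TMEDA chelate, hexavalent osmium) | BrC1=C[C@@H]3O[Os](=O)(=O)O[C@@H]3[C@H](OC(=O)c4ccccc4)[C@@H]1OCc2ccc(OC)cc2.CN(C)CCN(C)C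
F5 | step 5 | O5-benzoate of triol 6 (free O3–H and O4–H, all-cis) | BrC1=C[C@H](O)[C@H](O)[C@H](OC(=O)c3ccccc3)[C@@H]1OCc2ccc(OC)cc2
F6 | step 5 | O5-benzoate of bromo acetonide 7 | BrC1=C[C@@H]3OC(C)(C)O[C@@H]3[C@H](OC(=O)c4ccccc4)[C@@H]1OCc2ccc(OC)cc2
F7 | step 5 | O5-monobenzoate of diol 9 (free C7–OH) | OCC1=C[C@@H]3OC(C)(C)O[C@@H]3[C@H](OC(=O)c4ccccc4)[C@@H]1OCc2ccc(OC)cc2
F8 | step 6 | methyl ester analogue of 9 in which C7 is CO2Me (O5–H free) | COC(=O)C1=C[C@@H]3OC(C)(C)O[C@@H]3[C@H](O)[C@@H]1OCc2ccc(OC)cc2
F0 | step 8 | none | none
A1 | alternative 1 | furan | c1ccoc1
A2 | alternative 1 | 3-acryloyloxazolidin-2-one | C=CC(=O)N1CCOC1=O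
A3 | alternative 1 | endo adduct 3-(7-oxabicyclo[2.2.1]hept-5-ene-2-carbonyl)oxazolidin-2-one | O=C(N1CCOC1=O)[C@@H]1C[C@@H]2C=C[C@H]1O2
A4 | alternative 2 | (1E,3E)-1,4-diacetoxybuta-1,3-diene | CC(=O)O/C=C/C=C/OC(C)=O
A5 | alternative 2 | vinylene carbonate | O=C1OC=CO1
A6 | alternative 2 | meso all-cis 3,6-diacetoxycyclohex-1-ene-4,5-diyl carbonate | C1=C[C@H](OC(C)=O)[C@@H]2OC(=O)O[C@@H]2[C@@H]1OC(C)=O
A7 | alternative 3 | methyl 3-O-benzoyl-6-deoxy-2,4-bis-O-(triethylsilyl)-α-D-ribo-hex-5-enopyranoside (D-allo series) | C=C1O[C@H](OC)[C@H](O[Si](CC)(CC)CC)[C@H](OC(=O)c2ccccc2)[C@@H]1O[Si](CC)(CC)CC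
A8 | alternative 3 | 5-benzoyloxy-3-hydroxy-4,6-bis(triethylsilyloxy)cyclohexanone (C1 carbonyl, target numbering) | O=C1C[C@H](O)[C@H](O[Si](CC)(CC)CC)[C@H](OC(=O)c2ccccc2)[C@@H]1O[Si](CC)(CC)CC
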